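## Structural features

The target is a germacranolide: a ten-membered carbocycle (C1–C10) fused trans along C6–C7 to an α-methylene-γ-butyrolactone (O–C6, C7, C11, C12, exocyclic C13). The carbocycle carries a ketone at C9, a methyl-bearing methine at C10, an oxygen-free trimethylene chain C1–C3, a methyl-substituted tertiary carbinol at C4 and an (S)-2-methylbutanoate on the C5 oxygen. Four stereocentres are contiguous: C4 (R, fully substituted), C5 (S), C6 (R) and C7 (R), with C5/C6 in a threo diol pattern. C10 (S) is separated from them by the ketone, and a sixth centre sits in the acyl chain. Fragile points are the α-methylene lactone (a Michael acceptor that also isomerises), the two centres α to carbonyl groups (C10 and the acyl α-carbon), and the tertiary C4 alcohol under strong acid. The real difficulty is threefold: closing a medium ring on a chain that already carries the C4–C7 array, methylenating the lactone α-carbon next to a more acidic ketone, and fixing C10, which no neighbouring group controls. The key step exploits the fact that the C9 ketone is flanked by C10 and that C10 is bonded to the C1–C3 chain. With a temporary ester on C10 this carbon becomes a β-keto ester carbon acid, C1–C3 becomes an allyl electrophile, and the C1–C10 bond closes the ring.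

## Logic of the disconnections

28 to 26: the C11=C13 double bond is traced back to a C13–N bond of a β-amino lactone. The Michael acceptor is thereby unmasked last, so no earlier step has to tolerate it. The forward step must quaternise and eliminate without touching C10 or the acyl α-carbon.

26 to 23 and 24: the C5–O acyl bond is cut. The epimerisable acyl group then never meets a strong base, and the fragment left is a diol. The acylation must choose the secondary C5 hydroxyl over the tertiary C4 hydroxyl and must not racemise 24.

23 to 22 to 20: the two C–O bonds of the C4/C5 ketal are protecting-group bonds. The C10–H bond is then traced to a C10–ester bond and the C2–C3 single bond to a double bond. This brings back the β-keto ester and the allyl unit that the ring closure needs. The forward step must remove the ester without heat or strong base and must leave C10 in the (S) configuration.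

20 to 18: the C11–C13 bond is cut (Mannich reaction). It is placed while C10 is still quaternary, so the ketone can enolise only toward C8 and is easy to mask. The forward step must form the lactone enolate without touching the ketone.

18 to 17: the C1–C10 bond is cut. This opens the ten-membered ring to a chain with a β-keto ester at one end and an allylic carbonate at the other, with all four contiguous stereocentres already present. The forward step must close a ten-membered ring in preference to an eight-membered ring and to intermolecular reaction.

17 to 11 and 15: the C7–C8 bond is cut. The whole C8–C10 unit arrives as one nucleophile, and C7 is set from C6 by addition anti to the C6 substituent of a butenolide. The Lewis acid must spare the ketal and the allylic carbonate.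

15 to 14 to 13 to 12: two O–Si bonds and one ester exchange. The benzyl group is chosen for its later removal with hydrogen.

11 to 10 to 9 to 8: the carbonate C–O bond, the C4/C5 ketal and the lactone O6–C12 bond are cut in turn. The ketal thus sits on C5/C6 while the C4 ketone is made and on C4/C5 once O6 is in the lactone. Lactonisation must give the five-membered and not the six-membered lactone.

8 to 7: the C7=C11 double bond is cut to an aldehyde and a two-carbon phosphonate. The olefination must be Z-selective so that the ester can reach O6.

7 to 6: functional-group changes only. The E alkene comes from the alkyne and the aldehyde from the N-methoxy-N-methylamide. One hydride reagent must do both and stop at the aldehyde.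

6 to 5: the C4–CH3 bond is cut. C4 is set from C5 by chelation, so no new source of chirality is needed. The metal must bridge the ketone oxygen and O5.

5 to 3 and 4, then 3 to 2 to 1: the C3–C4 bond is cut to a C2-symmetric diamide and an alkyne. C5 and C6 come unchanged from the chiral pool. Only one of the two amide groups may react.

## Other disconnections considered

Alternative 1: The cut goes through C7–C11 and C8–C9 at once and leads to the eleven-membered β-keto lactone A2 (O6–C12 ester bond, C11 between C12 and the C9 ketone, vinyl group C7=C8 on C6). In the forward direction, irradiation of the enol of A2 would give a transannular [2+2] adduct, and retro-aldol cleavage of its cyclobutanol (C9–C11) would give A1, the saturated keto lactone with the C4/C5 acetonide.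
- In its favour: two C–C bonds and both rings arise in one operation. The medium ring comes from an eleven-membered lactone that ordinary lactonisation can close. A1 already has C1–C3 saturated and C10 as a methine, so no hydrogenation and no ester removal follow.
- Against it: a β-keto ester enol is less populated and a poorer partner in the De Mayo reaction than a 1,3-diketone enol. C7 is created in the cycloaddition. The cyclobutane must be cis-fused to the new lactone, so C8 and C9 lie on one face of it, while the trans lactone requires C5 on the other face. C5 is tied to C9 through C4–C3–C2–C1–C10, so the required adduct is a strained inside–outside tricycle, and the less strained mode would lead to the cis lactone.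
- Comparison: on step economy after ring formation this plan is the better one. It is the equal of the chosen plan in taking C4–C6 from the chiral pool and in leaving the ketone-versus-lactone methylenation problem open. On mechanism the chosen plan is safer, because it sets C7 by an intermolecular anti addition to a butenolide before the ring exists.

Alternative 2: The cut is C5–C6 and leads to the open-chain aldehyde A4, with the C6 aldehyde, a (Z)-γ-alkoxyallylstannane (Sn on C3, enol ether C4=C5) and a dithiane at C9. In the forward direction BF3·OEt2 would trigger an anti SE2' addition of C5 to the aldehyde and give A3 (C5 OMOM, C6 OH, E C3–C4 alkene, C7 isopropenyl).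
- In its favour: the ring closure itself creates two stereocentres (C5, C6) with the threo relationship the target needs, whereas the chosen ring closure creates none that lasts; on this point it is the better plan. The two oxygens leave the step differentiated. The isopropenyl group already holds C11–C13, so allylic oxidation and lactonisation would give the α-methylene lactone without enolate chemistry next to the ketone; this is also better than the chosen plan.
- Against it: C4 is still an alkene carbon in A3. The tertiary carbinol would have to be made by a regio- and face-selective hydration of a trisubstituted alkene on a flexible ten-membered ring. C7 and C10 must be set in an acyclic chain, and the aldehyde is epimerisable at C7. A stoichiometric chiral stannane and a late dithiane removal are needed.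
- Comparison: the two plans are equal in closing the medium ring late by a polar C–C bond formation. The chosen plan has C4 fixed before ring closure and fewer operations after it.

Alternative 3: The ten-membered ring is traced to the cis-decalin A6 (angular C9 hydroxyl, angular C4 methyl, C5 mesylate, C6 OTBS, C7 isopropenyl, C10 methyl). In the forward direction t-BuOK would form the C9 alkoxide, and Grob fragmentation of the C4–C9 bond with loss of mesylate would give A5 (C9 ketone, Z C4–C5 alkene).
- In its favour: the medium ring is made by breaking a bond of a six-membered bicycle, with no entropic penalty and no high dilution. As a ring-forming event this is more dependable than any macrocyclisation, and here the alternative is the better plan. The alkene geometry follows stereospecifically from the decalin, and the isopropenyl group again carries C11–C13.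
- Against it: C4 and C5 must be oxygenated after ring formation by syn dihydroxylation of the Z alkene. This gives the correct C4/C5 relationship (equal to the chosen plan on that point), but the face relative to C6 is not secured. The acyclic model for osmylation next to an allylic ether places the new C5 oxygen erythro to O6, whereas the target is threo. The isopropenyl alkene competes in the oxidation. The decalin needs three stereocentres (C4, C5, C9) that are built only to be destroyed.
- Comparison: C10 passes through basic ketone-forming conditions, so its control is the same as in the chosen plan (thermodynamic). The chosen plan is shorter after ring formation and has the C4/C5/C6 array secured from tartrate.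

Key step: step 14

Remarks on the chemistry:
- The C10 ester of the key-step compounds is carried as benzyl, not methyl, so that it can be removed by hydrogenolysis at room temperature together with the alkene reduction.
- C10 arises without control in steps 13 and 14, so 16–21 are written without a C10 descriptor; a configuration drawn there would be arbitrary. The same holds for C11 in 20–27.
- Assumption: at equilibrium the epimerisable C10 next to the C9 ketone prefers the (10S) configuration of the target.

## Steps

Step 1
Reactants: 1 diethyl D-tartrate
Product: 2 diethyl (4S,5S)-2,2-dimethyl-1,3-dioxolane-4,5-dicarboxylate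
Conditions: Me2C(OMe)2, p-toluenesulfonic acid monohydrate (cat.), cyclohexane, reflux, MeOH distilled off
Reagents that add atoms: 2,2-dimethoxypropane COC(C)(C)OC
Why: Acid-catalysed transketalisation of a threo 1,2-diol to the trans-dioxolane; neither stereocentre is touched.

Step 2
Reactants: 2 diethyl (4S,5S)-2,2-dimethyl-1,3-dioxolane-4,5-dicarboxylate
Product: 3 (4S,5S)-N4,N5-dimethoxy-N4,N5,2,2-tetramethyl-1,3-dioxolane-4,5-dicarboxamide
Conditions: MeNH(OMe)·HCl, i-PrMgCl, THF, −20 → 0 °C
Reagents that add atoms: N,O-dimethylhydroxylamine hydrochloride CNOC.Cl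
Why: Aminolysis of both esters by the magnesium amide (Weinreb amide formation from esters); the trans arrangement is the stable one, so the α-centres are not at risk.

Step 3
Reactants: 3 (4S,5S)-N4,N5-dimethoxy-N4,N5,2,2-tetramethyl-1,3-dioxolane-4,5-dicarboxamide; 4 tert-butyldimethyl(prop-2-yn-1-yloxy)silane
Product: 5 (4S,5S)-5-[4-(tert-butyldimethylsilyloxy)but-2-ynoyl]-N-methoxy-N,2,2-trimethyl-1,3-dioxolane-4-carboxamide
Conditions: 4 (1.15 equiv), i-PrMgCl, THF, 0 → 20 °C; then 3, THF, −20 → 0 °C; inverse quench into cold 1 M HCl
Reagents that add atoms: none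
Why: Weinreb ketone synthesis with an alkynyl Grignard reagent; the first addition leaves a magnesium-chelated adduct that deactivates the diamide toward a second addition, so the C2-symmetric diamide is desymmetrised, and the cold acidic quench stops the liberated amine from adding to the ynone.

Step 4
Reactants: 5 (4S,5S)-5-[4-(tert-butyldimethylsilyloxy)but-2-ynoyl]-N-methoxy-N,2,2-trimethyl-1,3-dioxolane-4-carboxamide
Product: 6 (4S,5S)-5-[(2R)-5-(tert-butyldimethylsilyloxy)-2-hydroxypent-3-yn-2-yl]-N-methoxy-N,2,2-trimethyl-1,3-dioxolane-4-carboxamide
Conditions: MeMgBr (Et2O solution), CH2Cl2, −78 °C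
Reagents that add atoms: methylmagnesium bromide C[Mg]Br
Why: Cram-chelate 1,2-addition: magnesium bridges the ketone oxygen and the α-oxygen O5 of the dioxolane, and methyl attacks the face on which C5 carries its hydrogen (away from C6), which gives (4R); at −78 °C the ynone reacts and the N-methoxy-N-methylamide does not, and a Grignard reagent without copper adds 1,2.

Step 5
Reactants: 6 (4S,5S)-5-[(2R)-5-(tert-butyldimethylsilyloxy)-2-hydroxypent-3-yn-2-yl]-N-methoxy-N,2,2-trimethyl-1,3-dioxolane-4-carboxamide
Product: 7 (4S,5S)-5-[(2R,3E)-5-(tert-butyldimethylsilyloxy)-2-hydroxypent-3-en-2-yl]-2,2-dimethyl-1,3-dioxolane-4-carbaldehyde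
Conditions: NaAlH2(OCH2CH2OMe)2 (3 equiv), THF, −20 → 20 °C; aq. KNaC4H4O6
Reagents that add atoms: none
Why: Two hydride reductions in one operation: the propargylic alkoxide directs a trans-hydroalumination, so protonolysis gives only the E alkene, and the N-methoxy-N-methylamide is reduced to a chelated aluminium hemiaminal that releases the aldehyde on work-up; the trans-dioxolane keeps the C4 hydroxyl from closing a lactol onto C7, which would be a trans-fused bicyclo[3.3.0] system.

Step 6
Reactants: 7 (4S,5S)-5-[(2R,3E)-5-(tert-butyldimethylsilyloxy)-2-hydroxypent-3-en-2-yl]-2,2-dimethyl-1,3-dioxolane-4-carbaldehyde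
Product: 8 methyl (2Z)-3-[(4R,5S)-5-[(2R,3E)-5-(tert-butyldimethylsilyloxy)-2-hydroxypent-3-en-2-yl]-2,2-dimethyl-1,3-dioxolan-4-yl]prop-2-enoate
Conditions: (CF3CH2O)2P(O)CH2CO2Me, KN(SiMe3)2, 18-crown-6, THF, −78 °C (anion preformed)
Reagents that add atoms: methyl bis(2,2,2-trifluoroethyl)phosphonoacetate COC(=O)CP(=O)(OCC(F)(F)F)OCC(F)(F)F
Why: Still–Gennari olefination: the electron-poor phosphonate eliminates faster than its adducts equilibrate, so the kinetic Z enoate forms, and α-alkoxy aldehydes are favourable substrates; the preformed stabilised anion leaves the tertiary hydroxyl alone.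

Step 7
Reactants: 8 methyl (2Z)-3-[(4R,5S)-5-[(2R,3E)-5-(tert-butyldimethylsilyloxy)-2-hydroxypent-3-en-2-yl]-2,2-dimethyl-1,3-dioxolan-4-yl]prop-2-enoate
Product: 9 (5R)-5-[(1S,2R,3E)-1,2,5-trihydroxy-2-methylpent-3-en-1-yl]furan-2(5H)-one
Conditions: p-toluenesulfonic acid monohydrate (0.2 equiv), MeOH, 25 → 40 °C
Reagents that add atoms: none
Why: Acid methanolysis removes the acetonide and the primary silyl ether, and the freed C6 hydroxyl closes the five-membered lactone onto the cis ester faster than the C5 hydroxyl could close a six-membered one; no stereocentre is touched, and the oxygenated carbons on both sides of C4 disfavour ionisation of the tertiary allylic alcohol.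

Step 8
Reactants: 9 (5R)-5-[(1S,2R,3E)-1,2,5-trihydroxy-2-methylpent-3-en-1-yl]furan-2(5H)-one
Product: 10 (5R)-5-[(4S,5R)-5-[(1E)-3-hydroxyprop-1-en-1-yl]-2,2,5-trimethyl-1,3-dioxolan-4-yl]furan-2(5H)-one
Conditions: Me2C(OMe)2, pyridinium p-toluenesulfonate (cat.), acetone, 25 °C; then MeOH, 0 °C
Reagents that add atoms: 2,2-dimethoxypropane COC(C)(C)OC
Why: Acetonide formation on the only 1,2-diol left (C4/C5, now that O6 is in the lactone); C3 and C6 sit cis on the dioxolane, and any mixed ketal on the primary hydroxyl is cleaved in the methanol stage.

Step 9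
Reactants: 10 (5R)-5-[(4S,5R)-5-[(1E)-3-hydroxyprop-1-en-1-yl]-2,2,5-trimethyl-1,3-dioxolan-4-yl]furan-2(5H)-one
Product: 11 methyl (2E)-3-[(4R,5S)-2,2,4-trimethyl-5-[(2R)-5-oxo-2,5-dihydrofuran-2-yl]-1,3-dioxolan-4-yl]prop-2-en-1-yl carbonate
Conditions: ClCO2Me, pyridine, CH2Cl2, 0 °C
Reagents that add atoms: methyl chloroformate COC(=O)Cl
Why: O-acylation of the primary allylic alcohol by a chloroformate; pyridine is too weak a base to deprotonate the butenolide at C6.

Step 10
Reactants: 12 methyl 2-methylacetoacetate
Product: 13 benzyl 2-methyl-3-oxobutanoate
Conditions: BnOH, 4-(dimethylamino)pyridine (cat.), toluene, reflux, MeOH distilled off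
Reagents that add atoms: benzyl alcohol OCc1ccccc1
Why: Transesterification of an enolisable β-keto ester through its acylketene, driven by removal of methanol.

Step 11
Reactants: 13 benzyl 2-methyl-3-oxobutanoate
Product: 14 benzyl 2-methyl-3-(trimethylsilyloxy)but-2-enoate
Conditions: Me3SiCl, Et3N, hexane, 25 °C
Reagents that add atoms: chlorotrimethylsilane C[Si](C)(C)Cl
Why: O-silylation of the enol of the β-keto ester (silyl enol ether formation under amine base).

Step 12
Reactants: 14 benzyl 2-methyl-3-(trimethylsilyloxy)but-2-enoate
Product: 15 1-benzyloxy-2-methyl-1,3-bis(trimethylsilyloxy)buta-1,3-diene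
Conditions: LiN(i-Pr)2 (commercial solution), THF, −78 °C; then Me3SiCl, −78 → 0 °C
Reagents that add atoms: chlorotrimethylsilane C[Si](C)(C)Cl
Why: Vinylogous deprotonation of the γ-methyl group gives the extended enolate, which is O-silylated to the 1,3-bis(silyloxy)diene (the standard two-stage preparation of such dienes).

Step 13
Reactants: 11 methyl (2E)-3-[(4R,5S)-2,2,4-trimethyl-5-[(2R)-5-oxo-2,5-dihydrofuran-2-yl]-1,3-dioxolan-4-yl]prop-2-en-1-yl carbonate; 15 1-benzyloxy-2-methyl-1,3-bis(trimethylsilyloxy)buta-1,3-diene
Product: 17 open-chain benzyl β-keto ester carbonate (key-step precursor), via bis-silyl adduct 16 (not isolated)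
Conditions: Me3SiOTf (0.2 equiv), 2,6-di-tert-butyl-4-methylpyridine (0.3 equiv), CH2Cl2, −78 °C; then 1 M HCl, THF, 0 °C
Reagents that add atoms: none
Why: Vinylogous Mukaiyama–Michael addition: silylation of the lactone carbonyl activates C7, and the terminal carbon of the diene attacks anti to the bulky C6 substituent, which sets (7R) and the trans lactone; the hindered pyridine keeps triflic acid away from the acetonide, and the acid work-up converts both silyl enol ethers of 16 into the lactone and the β-keto ester (C10 as a mixture).

Step 14
Reactants: 17 open-chain benzyl β-keto ester carbonate (key-step precursor)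
Product: 18 macrocyclic benzyl β-keto ester (key-step product)
Conditions: Pd(PPh3)4 (10 mol %), THF, 65 °C, slow addition of 17 to a final 2 mM
Reagents that add atoms: none
Why: Zerovalent palladium ionises the primary allylic methyl carbonate of 17; CO2 is lost and the methoxide formed deprotonates the β-keto ester, the only carbon acid of 17 in that pKa range, so no external base is needed. The stabilised enolate attacks the π-allyl ligand on the face away from palladium at C1 and forms the C1–C10 bond; the closest known reaction type is the Tsuji–Trost allylic alkylation run as a macrocyclisation of a β-keto ester under high dilution. The ten-membered carbocycle closes by attack on the allyl terminus remote from the tether, so all three allyl carbons end up in the ring; attack at C3 would give an eight-membered ring with a vinyl side chain. C3 is shielded by the fully substituted C4 whereas C1 is primary, which directs the nucleophile to C1. The syn π-allyl complex gives the E C2–C3 alkene, and since C4 has no hydrogen, diene formation by β-hydride elimination is excluded. The cis-dioxolane holds C3 and C6 on one face and the trans lactone fixes C5 and C8, which removes rotors from the chain and brings the ends together, while slow addition keeps intermolecular allylation down. The only new stereocentre is the quaternary C10; it is not controlled and need not be, because both epimers converge in step 16. The lactone α-methylene is more than ten pKa units less acidic than the β-keto ester and does not compete, and the allylic ketal C4–O bond is a far poorer leaving group than the carbonate.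

Step 15
Reactants: 18 macrocyclic benzyl β-keto ester (key-step product)
Product: 20 macrocyclic β-keto ester carrying CH2NMe2 at C11, via silyl enol ether 19 (not isolated)
Conditions: Me3SiOTf (1.2 equiv), Et3N, CH2Cl2, 0 °C; evaporate; LiN(i-Pr)2 (1.2 equiv), THF, −78 °C; [Me2N=CH2]I (1.1 equiv), −78 → −20 °C; aq. citric acid, then NaHCO3
Reagents that add atoms: dimethyl(methylidene)ammonium iodide C=[N+](C)C.[I-]
Why: The ketone is masked in the flask as its silyl enol ether (soft enolisation acts on the ketone, which can enolise only toward C8 because C10 is quaternary, and spares the lactone), LiN(i-Pr)2 then forms the lactone enolate at C11, which is aminomethylated in a Mannich reaction, and mild acid returns the ketone; an sp2 mask avoids the unfavourable ketalisation of a ten-membered-ring ketone, and the C11 configuration is irrelevant because C11 becomes trigonal in step 19.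

Step 16
Reactants: 20 macrocyclic β-keto ester carrying CH2NMe2 at C11
Product: 22 saturated (10S) ketone with C4/C5 acetonide and C11 CH2NMe2, via keto acid 21 (not isolated)
Conditions: H2 (1 atm), Pd/C (10 wt %), EtOAc, 25 °C; filter; AcOH (2 equiv), toluene, 70 °C; then 1,8-diazabicyclo[5.4.0]undec-7-ene (0.3 equiv), toluene, 25 °C
Reagents that add atoms: none
Why: Heterogeneous hydrogenation saturates C2–C3 and hydrogenolyses the benzyl ester, the β-keto acid 21 loses CO2 on warming through its enol, and amidine-catalysed enolisation then equilibrates C10 toward the epimer assumed more stable, (10S); the acetonide, lactone and tertiary amine are inert to these conditions.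

Step 17
Reactants: 22 saturated (10S) ketone with C4/C5 acetonide and C11 CH2NMe2
Product: 23 (4R,5S,6R,7R,10S)-13-(dimethylamino)-4,5-dihydroxy-9-oxogermacran-12,6-olide
Conditions: CF3CO2H/H2O/THF (2:1:2), 0 → 25 °C; NaHCO3 work-up
Reagents that add atoms: none
Why: Acid hydrolysis of the dioxolane; the protonated amine, the γ-lactone and the ketone are stable to aqueous acid at this temperature, and no stereocentre takes part.

Step 18
Reactants: 23 (4R,5S,6R,7R,10S)-13-(dimethylamino)-4,5-dihydroxy-9-oxogermacran-12,6-olide; 24 (S)-2-methylbutanoic acid
Product: 26 C5 (S)-2-methylbutanoate of 23, via mixed anhydride 25 (not isolated)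
Conditions: 24, 2,4,6-trichlorobenzoyl chloride, Et3N, THF, 25 °C; then 23, 4-(dimethylamino)pyridine, toluene, 25 → 40 °C
Reagents that add atoms: none
Why: Yamaguchi esterification: the mixed anhydride 25 acylates the secondary C5 hydroxyl under 4-(dimethylamino)pyridine catalysis while the tertiary C4 hydroxyl does not react; an α-alkyl acyl group does not form a ketene under these conditions, so the (S) centre of 24 is kept.

Step 19
Reactants: 26 C5 (S)-2-methylbutanoate of 23
Product: 28 CNP0144277.6, via ammonium iodide 27 (not isolated)
Conditions: MeI (excess), CH2Cl2, 25 °C; evaporate; NaHCO3, H2O/EtOAc, 25 °C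
Reagents that add atoms: none
Why: Exhaustive N-methylation turns the amine into a leaving group and bicarbonate effects E1cB elimination from the lactone α-carbon to the exocyclic methylene (the usual unmasking of an amine-protected α-methylene lactone); the conditions are too mild to epimerise C10 or the acyl α-carbon.

## Compound list

1 | diethyl D-tartrate, diethyl (2S,3S)-2,3-dihydroxybutanedioate | CCOC(=O)[C@@H](O)[C@H](O)C(=O)OCC | starting material
2 | diethyl (4S,5S)-2,2-dimethyl-1,3-dioxolane-4,5-dicarboxylate | CCOC(=O)[C@H]1OC(C)(C)O[C@@H]1C(=O)OCC | intermediate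
3 | (4S,5S)-N4,N5-dimethoxy-N4,N5,2,2-tetramethyl-1,3-dioxolane-4,5-dicarboxamide | CON(C)C(=O)[C@H]1OC(C)(C)O[C@@H]1C(=O)N(C)OC | intermediate
4 | tert-butyldimethyl(prop-2-yn-1-yloxy)silane | C#CCO[Si](C)(C)C(C)(C)C | starting material
5 | (4S,5S)-5-[4-(tert-butyldimethylsilyloxy)but-2-ynoyl]-N-methoxy-N,2,2-trimethyl-1,3-dioxolane-4-carboxamide | CON(C)C(=O)[C@H]1OC(C)(C)O[C@@H]1C(=O)C#CCO[Si](C)(C)C(C)(C)C | intermediate
6 | (4S,5S)-5-[(2R)-5-(tert-butyldimethylsilyloxy)-2-hydroxypent-3-yn-2-yl]-N-methoxy-N,2,2-trimethyl-1,3-dioxolane-4-carboxamide | CON(C)C(=O)[C@H]1OC(C)(C)O[C@@H]1[C@](C)(O)C#CCO[Si](C)(C)C(C)(C)C | intermediate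
7 | (4S,5S)-5-[(2R,3E)-5-(tert-butyldimethylsilyloxy)-2-hydroxypent-3-en-2-yl]-2,2-dimethyl-1,3-dioxolane-4-carbaldehyde | O=C[C@H]1OC(C)(C)O[C@@H]1[C@](C)(O)/C=C/CO[Si](C)(C)C(C)(C)C | intermediate
8 | methyl (2Z)-3-[(4R,5S)-5-[(2R,3E)-5-(tert-butyldimethylsilyloxy)-2-hydroxypent-3-en-2-yl]-2,2-dimethyl-1,3-dioxolan-4-yl]prop-2-enoate | COC(=O)/C=C\[C@H]1OC(C)(C)O[C@@H]1[C@](C)(O)/C=C/CO[Si](C)(C)C(C)(C)C | intermediate
9 | (5R)-5-[(1S,2R,3E)-1,2,5-trihydroxy-2-methylpent-3-en-1-yl]furan-2(5H)-one | OC/C=C/[C@@](C)(O)[C@@H](O)[C@@H]1OC(=O)C=C1 | intermediate
10 | (5R)-5-[(4S,5R)-5-[(1E)-3-hydroxyprop-1-en-1-yl]-2,2,5-trimethyl-1,3-dioxolan-4-yl]furan-2(5H)-one | OC/C=C/[C@@]1(C)OC(C)(C)O[C@H]1[C@@H]1OC(=O)C=C1 | intermediate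
11 | methyl (2E)-3-[(4R,5S)-2,2,4-trimethyl-5-[(2R)-5-oxo-2,5-dihydrofuran-2-yl]-1,3-dioxolan-4-yl]prop-2-en-1-yl carbonate | COC(=O)OC/C=C/[C@@]1(C)OC(C)(C)O[C@H]1[C@@H]1OC(=O)C=C1 | intermediate
12 | methyl 2-methylacetoacetate (racemic) | COC(=O)C(C)C(C)=O | starting material
13 | benzyl 2-methyl-3-oxobutanoate (racemic) | CC(=O)C(C)C(=O)OCc1ccccc1 | intermediate
14 | benzyl 2-methyl-3-(trimethylsilyloxy)but-2-enoate (E/Z mixture) | CC(O[Si](C)(C)C)=C(C)C(=O)OCc1ccccc1 | intermediate
15 | 1-benzyloxy-2-methyl-1,3-bis(trimethylsilyloxy)buta-1,3-diene | C=C(O[Si](C)(C)C)C(C)=C(OCc1ccccc1)O[Si](C)(C)C | intermediate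
16 | bis-silyl adduct: 2-(trimethylsilyloxy)-4,5-dihydrofuran of 11 carrying at C7 (trans to C5) the chain CH2–C(=O)–C(CH3)=C(OBn)(OSiMe3) | COC(=O)OC/C=C/[C@@]1(C)OC(C)(C)O[C@H]1[C@@H]1OC(O[Si](C)(C)C)=C[C@H]1CC(=O)C(C)=C(OCc1ccccc1)O[Si](C)(C)C | intermediate (not isolated)
17 | benzyl 4-[(2R,3R)-2-[(4S,5R)-5-[(1E)-3-(methoxycarbonyloxy)prop-1-en-1-yl]-2,2,5-trimethyl-1,3-dioxolan-4-yl]-5-oxooxolan-3-yl]-2-methyl-3-oxobutanoate (C10 epimers; key-step precursor) | COC(=O)OC/C=C/[C@@]1(C)OC(C)(C)O[C@H]1[C@@H]1OC(=O)C[C@H]1CC(=O)C(C)C(=O)OCc1ccccc1 | intermediate
18 | macrocyclic β-keto ester (key-step product): ten-membered ring C1–C10, C10 with CH3 and CO2CH2Ph (epimers), C9 ketone, E C2=C3, (4R,5S) C4/C5 acetonide, trans γ-lactone O–C6/C7–C11–C12 (6R,7R) | O=C(OCc1ccccc1)C1(C)C/C=C/[C@@]2(C)OC(C)(C)O[C@H]2[C@@H]2OC(=O)C[C@H]2CC1=O | intermediate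
19 | trimethylsilyl enol ether of 18 (C8=C9–OSiMe3) | O=C(OCc1ccccc1)C1(C)C/C=C/[C@@]2(C)OC(C)(C)O[C@H]2[C@@H]2OC(=O)C[C@H]2C=C1O[Si](C)(C)C | intermediate (not isolated)
20 | 18 carrying CH2N(CH3)2 at C11 (C10 and C11 epimers) | O=C(OCc1ccccc1)C1(C)C/C=C/[C@@]2(C)OC(C)(C)O[C@H]2[C@@H]2OC(=O)C(CN(C)C)[C@H]2CC1=O | intermediate
21 | β-keto acid: 20 with C2–C3 saturated and CO2H in place of CO2CH2Ph | OC(=O)C1(C)CCC[C@@]2(C)OC(C)(C)O[C@H]2[C@@H]2OC(=O)C(CN(C)C)[C@H]2CC1=O | intermediate (not isolated)
22 | (4R,5S,6R,7R,10S)-13-(dimethylamino)-4,5-(isopropylidenedioxy)-9-oxogermacran-12,6-olide (C11 epimers) | CN(C)CC1C(=O)O[C@@H]2[C@@H]1CC(=O)[C@@H](C)CCC[C@@]1(C)OC(C)(C)O[C@H]12 | intermediate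
23 | (4R,5S,6R,7R,10S)-13-(dimethylamino)-4,5-dihydroxy-9-oxogermacran-12,6-olide (C11 epimers) | CN(C)CC1C(=O)O[C@@H]2[C@@H]1CC(=O)[C@@H](C)CCC[C@@](C)(O)[C@H]2O | intermediate
24 | (S)-2-methylbutanoic acid | CC[C@H](C)C(=O)O | starting material
25 | (2S)-2-methylbutanoic 2,4,6-trichlorobenzoic anhydride | CC[C@H](C)C(=O)OC(=O)c1c(Cl)cc(Cl)cc1Cl | intermediate (not isolated)
26 | (4R,5S,6R,7R,10S)-13-(dimethylamino)-4-hydroxy-5-[(2S)-2-methylbutanoyloxy]-9-oxogermacran-12,6-olide (C11 epimers) | CN(C)CC1C(=O)O[C@@H]2[C@@H]1CC(=O)[C@@H](C)CCC[C@@](C)(O)[C@H]2OC(=O)[C@@H](C)CC | intermediate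
27 | trimethylammonium iodide of 26 | C[N+](C)(C)CC1C(=O)O[C@@H]2[C@@H]1CC(=O)[C@@H](C)CCC[C@@](C)(O)[C@H]2OC(=O)[C@@H](C)CC.[I-] | intermediate (not isolated)
28 | CNP0144277.6, (4R,5S,6R,7R,10S)-4-hydroxy-5-[(2S)-2-methylbutanoyloxy]-9-oxogermacr-11(13)-en-12,6-olide | C=C1C(=O)O[C@@H]2[C@@H]1CC(=O)[C@@H](C)CCC[C@@](C)(O)[C@H]2OC(=O)[C@@H](C)CC | target

## Step count and least certain steps

Total: 19 steps. Longest linear sequence: 16 steps (1 to 28 through steps 1–9 and 13–19); the branch from 12 to 15 has 3 steps.

Step 14 (key step). Most likely to go wrong: intermolecular allylation outrunning ring closure, because the ring-closing bond creates a quaternary carbon in a strained ten-membered transition state. Fallback, from 11 back to 18: benzyl acetoacetate (commercial, CC(=O)CC(=O)OCc1ccccc1) would be silylated as in steps 11 and 12 to benzyl 3-(trimethylsilyloxy)but-2-enoate F1 and then 1-benzyloxy-1,3-bis(trimethylsilyloxy)buta-1,3-diene F2. Addition of F2 to 11 under the conditions of step 13 should give the unmethylated open-chain β-keto ester F3. Closure with Pd(PPh3)4 then uses a less hindered carbon nucleophile and should give the unmethylated macrocyclic β-keto ester F4, which K2CO3 and MeI in acetone would C-methylate at C10 to rejoin the route at 18.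

Step 16. Most likely to go wrong: poor control of C10, either because protonation of the enol after decarboxylation and the later equilibration give a mixture, or because the equilibrium does not favour (10S). Fallback, from 20 to 22 with no new compound: the hydrogenolysis would be run with Pd/C and H2 in MeCN in the presence of a cinchona amino alcohol (cinchonine or cinchonidine, whichever matches the substrate). This is the known amino-alcohol-mediated decarboxylative protonation of benzyl β-keto esters, in which the enol is protonated under kinetic reagent control instead of thermodynamic control.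

Step 15. Most likely to go wrong: incomplete differentiation of the two carbonyl groups, that is aminomethylation at C8 through the silyl enol ether or proton transfer from the ketone side to the lactone enolate. Fallback, from 11 and 15 back to 20: the aminomethyl carbon would be introduced when the lactone enolate equivalent is formed regiospecifically. Adduct 16 would not be hydrolysed but treated in the same flask with [Me2N=CH2]I (CH2Cl2, −78 → 0 °C) to give the open-chain Mannich base F5, and Pd(PPh3)4 closure of F5 as in step 14 rejoins the route at 20.

Step 13. Most likely to go wrong: Lewis-acid activation of the allylic carbonate or of the dioxolane ketal competing with activation of the lactone carbonyl. Fallback, from 9 back to 17: 9 would be persilylated (Me3SiOTf, 2,6-lutidine) to the tris(trimethylsilyl) ether F6. Addition of 15 under Me3SiOTf catalysis and acid work-up should give the triol keto ester F7. Me2C(OMe)2 with pyridinium p-toluenesulfonate would then give the acetonide alcohol F8, and ClCO2Me in pyridine rejoins the route at 17.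

Step 4. Most likely to go wrong: poor facial selectivity if the dioxolane oxygen chelates magnesium too weakly, so that open-chain (Felkin–Anh) attack competes. Fallback, from 3 back to 6: the roles of the two carbon groups would be exchanged. MeMgBr (1.2 equiv) on 3 should give the methyl ketone F9, and the lithium acetylide of 4 (n-BuLi, THF, −78 °C, 12-crown-4) would add under non-chelating Felkin–Anh control, which places the alkynyl group where chelation would have placed methyl's partner and leads to the same (4R) alcohol 6.

Step 5. Most likely to go wrong: loss of chemoselectivity between the two hydride-consuming sites, that is collapse of the aluminium hemiaminal before work-up and further reduction of the aldehyde at the temperature the alkyne needs. Fallback, from 6 back to 7: the reduction would be driven to the alcohol level (NaAlH2(OCH2CH2OMe)2 as in step 5, then NaBH4 in MeOH on the crude product) to give the diol F10. The primary alcohol would then be oxidised selectively with 2,2,6,6-tetramethylpiperidin-1-oxyl (cat.) and PhI(OAc)2 to 7.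

## Further compounds

F1 | step 14 | benzyl 3-(trimethylsilyloxy)but-2-enoate | CC(O[Si](C)(C)C)=CC(=O)OCc1ccccc1
F2 | step 14 | 1-benzyloxy-1,3-bis(trimethylsilyloxy)buta-1,3-diene | C=C(O[Si](C)(C)C)C=C(OCc1ccccc1)O[Si](C)(C)C
F3 | step 14 | unmethylated open-chain β-keto ester (17 without the C10 methyl) | COC(=O)OC/C=C/[C@@]1(C)OC(C)(C)O[C@H]1[C@@H]1OC(=O)C[C@H]1CC(=O)CC(=O)OCc1ccccc1
F4 | step 14 | unmethylated macrocyclic β-keto ester (18 without the C10 methyl) | O=C(OCc1ccccc1)C1C/C=C/[C@@]2(C)OC(C)(C)O[C@H]2[C@@H]2OC(=O)C[C@H]2CC1=O
F0 | step 16 | none | none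
F5 | step 15 | open-chain Mannich base (17 carrying CH2NMe2 at C11) | COC(=O)OC/C=C/[C@@]1(C)OC(C)(C)O[C@H]1[C@@H]1OC(=O)C(CN(C)C)[C@H]1CC(=O)C(C)C(=O)OCc1ccccc1
F6 | step 13 | tris(trimethylsilyl) ether of 9 | C[Si](C)(C)OC/C=C/[C@@](C)(O[Si](C)(C)C)[C@@H](O[Si](C)(C)C)[C@@H]1OC(=O)C=C1
F7 | step 13 | triol keto ester (Michael adduct of 9 and 15) | OC/C=C/[C@@](C)(O)[C@@H](O)[C@@H]1OC(=O)C[C@H]1CC(=O)C(C)C(=O)OCc1ccccc1
F8 | step 13 | acetonide alcohol (17 with C1 hydroxyl in place of the carbonate) | OC/C=C/[C@@]1(C)OC(C)(C)O[C@H]1[C@@H]1OC(=O)C[C@H]1CC(=O)C(C)C(=O)OCc1ccccc1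
F9 | step 4 | (4S,5S)-5-acetyl-N-methoxy-N,2,2-trimethyl-1,3-dioxolane-4-carboxamide | CON(C)C(=O)[C@H]1OC(C)(C)O[C@@H]1C(C)=O
F10 | step 5 | (2R,3E)-5-(tert-butyldimethylsilyloxy)-2-[(4S,5R)-5-(hydroxymethyl)-2,2-dimethyl-1,3-dioxolan-4-yl]pent-3-en-2-ol | OC[C@H]1OC(C)(C)O[C@@H]1[C@](C)(O)/C=C/CO[Si](C)(C)C(C)(C)C
A1 | alternative 1 | (4R,5S,6R,7R,10S)-4,5-(isopropylidenedioxy)-9-oxo-13-norgermacran-12,6-olide | O=C1C[C@H]2CC(=O)[C@@H](C)CCC[C@@]3(C)OC(C)(C)O[C@H]3[C@@H]2O1
A2 | alternative 1 | eleven-membered β-keto lactone with C6 vinyl, C4/C5 acetonide and C10 methyl | C=C[C@H]1OC(=O)CC(=O)[C@@H](C)CCC[C@@]2(C)OC(C)(C)O[C@H]21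
A3 | alternative 2 | ten-membered ring with C6 hydroxyl, C5 MOM ether, E C3–C4 alkene, C7 isopropenyl and C9 dithiane | C=C(C)[C@H]1CC2(SCCCS2)[C@@H](C)CC/C=C(\C)/[C@@H](OCOC)[C@@H]1O
A4 | alternative 2 | open-chain C6 aldehyde with C7 isopropenyl, C9 dithiane, C10 methyl, C3 tributylstannyl and (Z) C4=C5 MOM enol ether | C=C(C)[C@H](C=O)CC1(SCCCS1)[C@@H](C)CC[C@H]([Sn](CCCC)(CCCC)CCCC)/C(C)=C\OCOC
A5 | alternative 3 | ten-membered C9 ketone with Z C4–C5 alkene, C6 TBS ether and C7 isopropenyl | C=C(C)[C@H]1CC(=O)[C@@H](C)CCC/C(C)=C\[C@@H]1O[Si](C)(C)C(C)(C)C
A6 | alternative 3 | cis-decalin with angular C9 hydroxyl, angular C4 methyl, C5 mesylate, C6 TBS ether, C7 isopropenyl and C10 methyl | C=C(C)[C@H]1C[C@]2(O)[C@@H](C)CCC[C@]2(C)[C@H](OS(C)(=O)=O)[C@@H]1O[Si](C)(C)C(C)(C)C
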